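Two questions carry us along the row of flasks eta, zeta, delta and beta, where D is charged at rising strength against the same Z: how fast does D go while Z stands at its charge, and how much does the fall of Z change that in beta, the flask with 0.15 M of D?

| flask | D | Z | remark | time |
|---|---|---|---|---|
| grey | 0.0060 M | 0.21 M | run made earlier |  |
| red | 0.0060 M | 0.61 M | run made earlier |  |
| eta | 0.0060 M | 0.306 M |  | 8.0 h |
| zeta | 0.020 M | 0.306 M |  | 8.0 h |
| delta | 0.060 M | 0.306 M |  | 8.0 h |
| beta | 0.15 M | 0.306 M |  | 8.0 h |

- grey (time / min: G / %, D / %): 8.00: 2.8, 97.2; 12.0: 2.1, 96.7; 20.0: 3.7, 95.0; 25.0: 3.7, 95.3; 40.0: 6.5, 92.0; 60.0: 9.9, 88.4; 90.0: 16.6, 83.0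
- red (time / min: G / %, D / %): 15.0: 8.9, 92.9; 30.0: 16.0, 82.2; 40.0: 19.6, 79.5; 60.0: 28.2, 71.5; 80.0: 33.9, 62.9; 90.0: 38.9, 61.7

(scatter of a reading: 1 percentage point)

- the analysis behind the earlier runs scatters by 1 percentage point, standard deviation
- "hardly changes" means that all values lie within two and a half points (for a concentration: within two and a half percent of the largest)

- [G] at the end for eta, zeta, delta, beta, in this order
- the shape of the row from first to last (rises all the way / rises, then falls / falls, then rises / falls all the way / hardly changes)

For the first question we read k′, the first-order constant of the fall of D, as ln(D charged / D left)/t at the last reading of each earlier run. This gives 0.00207 min⁻¹ in grey and 0.00537 min⁻¹ in red, a ratio of 2.59 against 2.90 in Z, which under the scatter of 1 percentage point we take as first order in Z. G and D at the last two red readings add up to 96.8 % and 101 % of the charge, which leaves a small loss to other products open, so counting G as what D has lost is a working assumption of ours and not a finding. Pooling both runs, the sum of k′ over the sum of Z, and scaling to 0.306 M of Z gives τ = 4.16 h, the pseudo-first-order half-life of D while Z stands at its charge. In eta, Z is 51.0 times D, so τ holds throughout, and 8.0 h leaves 26.4 % of D, which on that assumption makes G 0.00442 M.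

For the second question, D in beta, the limiting reagent, amounts to 49.0 % of the Z charged, so Z sinks and τ lengthens. The mixed second-order law with the same constant gives G = 0.0984 M, or 65.6 % of the charge against 73.6 % in eta. The charge grows 25.0-fold while that share falls 1.12-fold, so we expect the row to rise.

The forecast gave 0.0044 M, 0.0146 M, 0.0426 M and 0.099 M, rises all the way, equal to ours at eta and slightly above ours at beta, with the caution that “the scatter does not firmly exclude other orders”.

The flasks give 0.00380 M, 0.0125 M, 0.0366 M and 0.0854 M: rises all the way.

    G ⇌ E (K = 0.140, k = 0.0860 h⁻¹)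
    D → X (k = 0.0140 h⁻¹)
    D + Z → G (k = 0.560 M⁻¹ h⁻¹)

At the end of eta, G is still made 6.10 times faster than it is used up, each step taken net, and it stands at 63.3 % of the charge, while D has lost 77.0 %. With τ, eta should keep 26.4 % of its D, and it keeps 23.0 %. In beta, Z stands at 78.4 % of its charge after 4.00 h, which stretches τ to 5.31 h and leaves 35.2 % of D, where beta holds 29.7 %.

The runs are calculated from invented constants; scatter was added.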